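**Plan**

1. Numbering used here: lactone ring A = C1 (the =CH on C10), C2, C3 (C=O), O, C4 (CMe2), C5, C10; ring B = C5–C10; ring C = C8, C9, C11, C12, C13, C14; ring D = C12, C13, C14, C15 (C=O), C16 (C(Me)OH), C17 (C=O). C13 carries the =CH2 and C14 the CO2Me.
2. Retrosynthetic cuts: ring D at C16–OH, C16–Me and C15–C16 (Claisen); ring A at C1=C2 (metathesis) and the O–C3 acrylate ester; rings B and C together at C8–C9 and C13–C14 (one radical cascade); then C8=C14 (Knoevenagel), C9–C10 (aldol), C10–Me and C11–C12 (propargylic allylation).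
3. Enabling feature: C14 carries two acyl groups and sits in ring C between quaternary C8 and C13 with its exocyclic methylene. C8 is therefore the β-carbon of an alkylidene malonate, C14 a stabilised radical site and C13=CH2 a reduced alkyne, so a radical at the ring-fusion carbon C9 can relay C9→C8 and C14→C13 and close rings B and C in one event.
4. Forward order: γ-lactone (C1, C10, C5, C4, O; a temporary ring from (S)-α-terpineol) → aldol at C10/C9 → cascade (rings B, C) → lactone rebuilt into ring A (C10 vinyl, C4 acrylate, metathesis) → spare alkyne to methyl ketone → Claisen closure of ring D → C16 methylation and hydroxylation.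
5. Stereochemistry: C5 from (S)-α-terpineol; C10 by aldol anti to the C5 side chain on the lactone; C8, C9 and C12 in the cascade (chair transition states, convergent in C9, group-selective between the two alkynes on prochiral C12); C14 because the Claisen closure can only use the ester syn-axial to the C12 acyl group; C16 by exo-face hydroxylation.

Key step: step 10

Remark: (S)-(−)-α-terpineol of high enantiomeric purity is taken as commercial (it is otherwise available by Markovnikov hydration of (S)-limonene); the SiMe3 caps on both alkynes and the γ-lactone are helper groups, removed in steps 11, 16 and 12–15.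

**Route**

Step 1
Reactants: 1 ethyl acetate; 2 (trimethylsilyl)acetylene
Product: 3 3-methyl-1,5-bis(trimethylsilyl)penta-1,4-diyn-3-ol
Conditions: 2 (2.2 equiv), n-BuLi (2.2 equiv), THF, −78 °C; then 1, −78 to 0 °C; aq. NH4Cl
Reagents that add atoms: none
Why: Double addition of the lithium acetylide to the ester (the intermediate ynone is more electrophilic than the ester) should give the tertiary bis-propargylic alcohol.

Step 2
Reactants: 3 diynol
Product: 4 4-methyl-6-(trimethylsilyl)-4-[(trimethylsilyl)ethynyl]hex-1-en-5-yne
Conditions: allylSiMe3 (3 equiv), FeCl3 (10 mol%), CH2Cl2, 0 °C to rt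
Reagents that add atoms: allyltrimethylsilane C=CC[Si](C)(C)C
Why: Lewis-acid ionisation gives a methyl-substituted bis-propargylic cation that the allylsilane should capture at the central carbon, the alkyne termini being blocked by SiMe3 (Hosomi–Sakurai-type propargylic substitution), which builds the prochiral quaternary carbon that becomes C12.

Step 3
Reactants: 4 enediyne
Product: 5 3-methyl-5-(trimethylsilyl)-3-[(trimethylsilyl)ethynyl]pent-4-ynal
Conditions: O3, CH2Cl2, −78 °C (stopped at alkene consumption); PPh3, −78 °C to rt
Reagents that add atoms: ozone [O-][O+]=O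
Why: Ozonolysis with reductive work-up should cleave the terminal alkene far faster than the silyl-capped alkynes.

Step 4
Reactants: 6 (S)-(−)-α-terpineol
Product: 8 (4S)-5,5-dimethyl-4-(3-oxobutyl)oxolan-2-one, via hydroxy keto acid 7 (not isolated)
Conditions: RuCl3·xH2O (2 mol%), NaIO4 (4 equiv), EtOAc/MeCN/H2O, rt; then 1 M HCl
Reagents that add atoms: sodium periodate [Na+].[O-]I(=O)(=O)=O
Why: RuO4-type oxidative cleavage of the trisubstituted ring alkene gives methyl ketone plus carboxylic acid, and the γ-hydroxy acid should lactonise on acidification; the stereocentre (later C5) is not touched.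

Step 5
Reactants: 8 keto lactone
Product: 9 (4S)-5,5-dimethyl-4-[2-(2-methyl-1,3-dioxolan-2-yl)ethyl]oxolan-2-one
Conditions: HOCH2CH2OH (3 equiv), TsOH·H2O (cat.), PhH, reflux, Dean–Stark
Reagents that add atoms: ethylene glycol OCCO
Why: Ketalisation masks the more acidic methyl ketone so that the lactone can be enolised in the next two steps.

Step 6
Reactants: 9 ketal lactone
Product: 10 (4S)-3,5,5-trimethyl-4-[2-(2-methyl-1,3-dioxolan-2-yl)ethyl]oxolan-2-one (3-methyl mainly trans to the 4-side chain)
Conditions: LiN(i-Pr)2 (1.1 equiv), THF, −78 °C; MeI, −78 to −40 °C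
Reagents that add atoms: iodomethane CI
Why: Lactone enolate alkylation at the only α-position (the future C10) should occur anti to the C5 side chain; the new centre is re-enolised in step 7, so its configuration does not matter.

Step 7
Reactants: 10 α-methyl lactone; 5 aldehyde
Product: 12 keto aldol [(4S)-3-(1-hydroxy-3-methyl-5-(trimethylsilyl)-3-[(trimethylsilyl)ethynyl]pent-4-yn-1-yl)-3,5,5-trimethyl-4-(3-oxobutyl)oxolan-2-one; new chain trans and 3-methyl cis to the 4-side chain; carbinol epimers], via ketal aldol 11 (not isolated)
Conditions: LiN(i-Pr)2 (1.2 equiv), THF, −78 °C; 5, −78 °C; then 1 M HCl/THF, −78 °C to rt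
Reagents that add atoms: water O
Why: Aldol addition of the tetrasubstituted lithium lactone enolate should take place on the face anti to the C5 side chain and so set quaternary C10 (C9 chain trans, methyl cis to the C5 substituent), while the C9 carbinol configuration is irrelevant and the acidic work-up hydrolyses the ketal.

Step 8
Reactants: 12 keto aldol
Product: 13 O-phenyl thionocarbonate of 12 at the C9 carbinol
Conditions: PhOC(S)Cl (2 equiv), pyridine (4 equiv), DMAP (0.2 equiv), CH2Cl2, 0 °C to rt
Reagents that add atoms: O-phenyl chlorothionoformate S=C(Cl)Oc1ccccc1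
Why: Acylation under non-basic conditions should avoid retro-aldol cleavage and install the thionocarbonate as radical precursor (Barton–McCombie activation).

Step 9
Reactants: 13 thionocarbonate ketone
Product: 14 dimethyl alkylidene malonate of 13 [C8(Me)=C14(CO2Me)2]
Conditions: CH2(CO2Me)2 (1.5 equiv), TiCl4 (2.5 equiv), pyridine (5 equiv), THF, 0 °C to rt
Reagents that add atoms: dimethyl malonate COC(=O)CC(=O)OC
Why: TiCl4/pyridine Knoevenagel condensation of the unhindered methyl ketone should give the tetrasubstituted alkylidene malonate, with no E/Z issue because the two esters are identical.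

Step 10
Reactants: 14 cascade precursor
Product: 15 tricyclic γ-lactone with rings B and C closed [C8–Me and C10–Me on one face; C5–H, C9–H and the C12 silylethynyl group on the other; C12–Me equatorial; C13=CH(SiMe3) as E/Z mixture; C14(CO2Me)2]
Conditions: Bu3SnH (1.5 equiv) and AIBN (0.3 equiv) by syringe pump over 8 h, PhMe (0.005 M), 110 °C
Reagents that add atoms: none
Why: Bu3Sn• adds to the C=S group and β-scission releases the secondary C9 radical (both C9 epimers of 14 give the same planar radical, so the step is stereoconvergent); this radical adds 6-exo-trig to C8, the β-carbon of the alkylidene malonate, closing ring B and forming C8–C9, and the resulting malonyl radical at C14 adds 6-exo-dig to the internal carbon C13 of one of the two diastereotopic silylalkynes, closing ring C and forming C13–C14, after which the α-silylvinyl radical takes H from Bu3SnH. The closest known reaction type is Barton–McCombie radical generation followed by a tandem Giese-type cyclisation and a group-selective radical cyclisation onto an alkyne. Ring B should close through a chair locked by the trans-fused γ-lactone (C10–Me and C5–H axial): the bulky C(CO2Me)2 terminus stays equatorial, so C8–Me becomes axial and syn to C10–Me, and the C11 chain on C9 is equatorial, which gives the trans B/C junction with C9–H anti to both methyl groups. Ring C should close through a chair in which the rod-like silylethynyl group (A value about 0.4–0.5 kcal/mol) rather than methyl (about 1.7) is axial at C12, which sets C12 and leaves the unreacted alkyne syn-axial to one ester on C14. The step needs attack at C8 and exo attack at C13 to outrun early reduction: the two esters polarise C8, the SiMe3 caps block endo attack and stannyl addition, C1 is kept as a lactone carbonyl so that the C9 radical has no neighbouring vinyl group that could migrate, and Bu3SnH is kept dilute by slow addition.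

Step 11
Reactants: 15 vinylsilane
Product: 16 tricyclic γ-lactone with C13=CH2 (alkynyl SiMe3 retained)
Conditions: CF3CO2H/CH2Cl2 (1:4), 0 °C to rt
Reagents that add atoms: none
Why: Ipso-protonation of the vinylsilane gives a β-silyl cation that loses silicon (protodesilylation); the alkene cannot migrate because both neighbours are quaternary, and the alkynylsilane should survive.

Step 12
Reactants: 16 γ-lactone
Product: 17 lactol (C1–OH, anomer mixture)
Conditions: i-Bu2AlH (1.2 equiv), CH2Cl2, −78 °C; aq. potassium sodium tartrate
Reagents that add atoms: none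
Why: Partial reduction should be selective for the γ-lactone, because the two malonate esters on C14 are flanked by fully substituted C8 and C13 and are much more hindered.

Step 13
Reactants: 17 lactol
Product: 18 vinyl carbinol [C10–CH=CH2; C5–C(CH3)2OH]
Conditions: Ph3PCH3Br (4 equiv), KOt-Bu (3.8 equiv), THF, 0 to 60 °C
Reagents that add atoms: methyltriphenylphosphonium bromide C[P+](c1ccccc1)(c1ccccc1)c1ccccc1.[Br-]
Why: Wittig methylenation of the ring-opened hydroxy aldehyde gives the C10 vinyl group (C1) and frees the C4 tertiary alcohol; no stereocentre is affected.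

Step 14
Reactants: 18 vinyl carbinol
Product: 19 acrylate ester of the C4 tertiary alcohol
Conditions: KN(SiMe3)2 (1.1 equiv), THF, −78 °C; CH2=CHCOCl (1.5 equiv), −78 to 0 °C
Reagents that add atoms: acryloyl chloride C=CC(=O)Cl
Why: O-acylation via the potassium alkoxide overcomes the hindrance of the tertiary alcohol; the C14 esters have no α-hydrogen and are shielded.

Step 15
Reactants: 19 acrylate
Product: 20 ring-A α,β-unsaturated ε-lactone (rings A, B, C; C12–C≡C–SiMe3; C14(CO2Me)2; C13=CH2)
Conditions: second-generation Hoveyda–Grubbs catalyst (10 mol%), PhMe (0.003 M), 90 °C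
Reagents that add atoms: none
Why: Ring-closing metathesis between the acrylate and the C10 vinyl group should close the seven-membered ring with the necessarily cis C1=C2 bond, while the C13 methylene between two quaternary carbons and the silyl-capped alkyne stay out of the reaction.

Step 16
Reactants: 20 silylalkyne
Product: 21 C12 methyl ketone (C17=O, C16H3)
Conditions: Ph3PAuNTf2 (5 mol%), H2O (5 equiv), 1,4-dioxane, 60 °C
Reagents that add atoms: water O
Why: Gold-catalysed alkyne hydration should place oxygen on C17 (β-silicon effect and participation of the syn-axial ester), and the α-silyl ketone formed loses silicon under the conditions to give the methyl ketone.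

Step 17
Reactants: 21 methyl ketone
Product: 22 tetracyclic 1,3-diketone (ring D closed; C16H2; the 16-demethyl-16-deoxy analogue of the target)
Conditions: LiN(SiMe3)2 (2.2 equiv), THF, −78 to 0 °C; aq. NH4Cl
Reagents that add atoms: none
Why: Intramolecular Claisen (Dieckmann-type) condensation: the only enolisable site (C16) can reach only the ester syn-axial on C14, so ring D closes across the 1,3-diaxial positions and C14 becomes a stereocentre with the remaining CO2Me equatorial; the diketone enolate drives the reaction.

Step 18
Reactants: 22 1,3-diketone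
Product: 23 16-deoxy analogue of the target (C16–H, C16–Me; epimers/enol)
Conditions: K2CO3 (1.5 equiv), MeI (1.1 equiv), acetone, rt
Reagents that add atoms: iodomethane CI
Why: C-alkylation of the cyclic 1,3-diketone enolate with the soft electrophile MeI should place the methyl group on C16; its configuration is erased in step 19.

Step 19
Reactants: 23 2-methyl-1,3-diketone
Product: 24 target preaustinoid (ring D 16-hydroxy-16-methyl-15,17-dione; OH syn to C13)
Conditions: Cs2CO3 (20 mol%), O2 (1 atm), P(OEt)3 (2 equiv), DMSO, rt
Reagents that add atoms: dioxygen O=O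
Why: Enolate autoxidation with in situ phosphite reduction of the hydroperoxide (α-hydroxylation of a 1,3-dicarbonyl) should deliver oxygen to the exo face of ring D, on the side of the C13 bridge and away from C9–H and C11, which puts OH syn to C13 and the methyl group endo as in the target.

**Compound list**

1 | ethyl acetate | CCOC(C)=O | starting material
2 | (trimethylsilyl)acetylene | C#C[Si](C)(C)C | starting material
3 | 3-methyl-1,5-bis(trimethylsilyl)penta-1,4-diyn-3-ol | CC(O)(C#C[Si](C)(C)C)C#C[Si](C)(C)C | intermediate
4 | 4-methyl-6-(trimethylsilyl)-4-[(trimethylsilyl)ethynyl]hex-1-en-5-yne | C=CCC(C)(C#C[Si](C)(C)C)C#C[Si](C)(C)C | intermediate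
5 | 3-methyl-5-(trimethylsilyl)-3-[(trimethylsilyl)ethynyl]pent-4-ynal | O=CCC(C)(C#C[Si](C)(C)C)C#C[Si](C)(C)C | intermediate
6 | (S)-(−)-α-terpineol | CC1=CC[C@H](CC1)C(C)(C)O | starting material
7 | (3S)-3-(2-hydroxypropan-2-yl)-6-oxoheptanoic acid (not isolated) | CC(=O)CC[C@@H](CC(=O)O)C(C)(C)O | intermediate
8 | (4S)-5,5-dimethyl-4-(3-oxobutyl)oxolan-2-one | CC(=O)CC[C@H]1CC(=O)OC1(C)C | intermediate
9 | (4S)-5,5-dimethyl-4-[2-(2-methyl-1,3-dioxolan-2-yl)ethyl]oxolan-2-one | CC1(CC[C@H]2CC(=O)OC2(C)C)OCCO1 | intermediate
10 | (4S)-3,5,5-trimethyl-4-[2-(2-methyl-1,3-dioxolan-2-yl)ethyl]oxolan-2-one, trans isomer shown | CC1(CC[C@H]2[C@H](C)C(=O)OC2(C)C)OCCO1 | intermediate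
11 | ketal aldol: 10 carrying at C3 the 1-hydroxy-3-methyl-5-(trimethylsilyl)-3-[(trimethylsilyl)ethynyl]pent-4-yn-1-yl chain, trans to the 4-side chain; carbinol epimers (not isolated) | CC1(CC[C@H]2[C@](C)(C(O)CC(C)(C#C[Si](C)(C)C)C#C[Si](C)(C)C)C(=O)OC2(C)C)OCCO1 | intermediate
12 | keto aldol: as 11 with free 3-oxobutyl chain | CC(=O)CC[C@H]1[C@](C)(C(O)CC(C)(C#C[Si](C)(C)C)C#C[Si](C)(C)C)C(=O)OC1(C)C | intermediate
13 | O-phenyl thionocarbonate of 12 | CC(=O)CC[C@H]1[C@](C)(C(OC(=S)Oc2ccccc2)CC(C)(C#C[Si](C)(C)C)C#C[Si](C)(C)C)C(=O)OC1(C)C | intermediate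
14 | alkylidene malonate (cascade precursor) | COC(=O)C(C(=O)OC)=C(C)CC[C@H]1[C@](C)(C(OC(=S)Oc2ccccc2)CC(C)(C#C[Si](C)(C)C)C#C[Si](C)(C)C)C(=O)OC1(C)C | intermediate
15 | tricyclic γ-lactone, C13=CH(SiMe3), C12 axial C≡C–SiMe3, C14 diester | C[Si](C)(C)C=C1[C@](C)(C#C[Si](C)(C)C)C[C@H]2[C@]3(C)C(=O)OC(C)(C)[C@H]3CC[C@]2(C)C1(C(=O)OC)C(=O)OC | intermediate
16 | tricyclic γ-lactone, C13=CH2 | C=C1[C@](C)(C#C[Si](C)(C)C)C[C@H]2[C@]3(C)C(=O)OC(C)(C)[C@H]3CC[C@]2(C)C1(C(=O)OC)C(=O)OC | intermediate
17 | lactol of 16 | C=C1[C@](C)(C#C[Si](C)(C)C)C[C@H]2[C@]3(C)C(O)OC(C)(C)[C@H]3CC[C@]2(C)C1(C(=O)OC)C(=O)OC | intermediate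
18 | C10-vinyl, C4 tertiary alcohol | C=C1[C@](C)(C#C[Si](C)(C)C)C[C@H]2[C@](C)(C=C)[C@@H](C(C)(C)O)CC[C@]2(C)C1(C(=O)OC)C(=O)OC | intermediate
19 | acrylate of 18 | C=C1[C@](C)(C#C[Si](C)(C)C)C[C@H]2[C@](C)(C=C)[C@@H](C(C)(C)OC(=O)C=C)CC[C@]2(C)C1(C(=O)OC)C(=O)OC | intermediate
20 | ring-A unsaturated ε-lactone, silylalkyne, diester | C=C1[C@](C)(C#C[Si](C)(C)C)C[C@H]2[C@]3(C)C=CC(=O)OC(C)(C)[C@H]3CC[C@]2(C)C1(C(=O)OC)C(=O)OC | intermediate
21 | C12 methyl ketone | C=C1[C@](C)(C(C)=O)C[C@H]2[C@]3(C)C=CC(=O)OC(C)(C)[C@H]3CC[C@]2(C)C1(C(=O)OC)C(=O)OC | intermediate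
22 | tetracyclic 1,3-diketone (C16H2; 16-demethyl-16-deoxy analogue of the target) | C=C1[C@@]2(C)C[C@H]3[C@]4(C)C=CC(=O)OC(C)(C)[C@H]4CC[C@]3(C)[C@]1(C(=O)OC)C(=O)CC2=O | intermediate
23 | 16-deoxy analogue of the target (C16 epimers) | C=C1[C@@]2(C)C[C@H]3[C@]4(C)C=CC(=O)OC(C)(C)[C@H]4CC[C@]3(C)[C@]1(C(=O)OC)C(=O)C(C)C2=O | intermediate
24 | target preaustinoid: tetracycle with ring-A enoate ε-lactone, C13=CH2, C14–CO2Me and ring-D 16-hydroxy-16-methyl-15,17-dione (OH syn to C13) | C=C1[C@@]2(C)C[C@H]3[C@]4(C)C=CC(=O)OC(C)(C)[C@H]4CC[C@]3(C)[C@]1(C(=O)OC)C(=O)[C@@](C)(O)C2=O | target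

**Step count and risks**

Total step count: 19. Longest linear sequence: 16 (steps 4–19 from α-terpineol; steps 1–3 make aldehyde 5).

Step 10. What may go wrong: the malonyl radical at C14 is reduced by Bu3SnH before it closes ring C, so the cascade stops after ring B. Fallback: set out from 14 and run the tin hydride reaction at ordinary concentration (0.05 M, no slow addition) so that only ring B closes, giving the ring-B-closed malonate F1. Then regenerate the C14 radical oxidatively with Mn(OAc)3·2H2O in EtOH at 70 °C, where no fast hydride donor competes with the 6-exo-dig closure and the vinyl radical takes hydrogen from the solvent. This comes back to the route at 15.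

Step 15. What may go wrong: slow ring closure at the hindered vinyl group on quaternary C10, with acrylate oligomerisation or alkyne–carbene side reactions taking over. Fallback: set out from lactol 17 and use a (Z)-selective Horner–Wadsworth–Emmons olefination with methyl bis(2,2,2-trifluoroethyl)phosphonoacetate (KN(SiMe3)2, 18-crown-6, THF, −78 °C, cold quench) to give the (Z)-hydroxy enoate F2. Lactonise it onto the tertiary alcohol under neutral transesterification catalysis (Bu2SnO, PhMe, reflux), which avoids alkoxide-induced oxa-Michael closure. This comes back at 20 and bypasses 18 and 19.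

Step 18. What may go wrong: O-methylation or double C-methylation of the ambident diketone enolate. Fallback: set out from 20 and put the methyl group on carbon before ring D exists. Bu4NF/AcOH in THF removes the alkynyl silyl group to give the terminal alkyne F3; LiN(SiMe3)2 then MeI gives the propynyl compound F4; Ph3PAuNTf2/H2O hydration, steered to C17 by the syn-axial ester, gives the ethyl ketone F5; LiN(SiMe3)2 Claisen closure then gives 23 directly, bypassing 21 and 22.

**Further compounds**

F1 | step 10 | ring-B-closed malonate (C14–H, both silylalkynes intact) | C[Si](C)(C)C#CC(C)(C#C[Si](C)(C)C)C[C@H]1[C@]2(C)C(=O)OC(C)(C)[C@H]2CC[C@]1(C)C(C(=O)OC)C(=O)OC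
F2 | step 15 | (Z)-hydroxy enoate (C10–CH=CH–CO2Me cis, C4–OH free) | C=C1[C@](C)(C#C[Si](C)(C)C)C[C@H]2[C@](C)(/C=C\C(=O)OC)[C@@H](C(C)(C)O)CC[C@]2(C)C1(C(=O)OC)C(=O)OC
F3 | step 18 | terminal alkyne from 20 | C=C1[C@](C)(C#C)C[C@H]2[C@]3(C)C=CC(=O)OC(C)(C)[C@H]3CC[C@]2(C)C1(C(=O)OC)C(=O)OC
F4 | step 18 | C12 propynyl compound | C=C1[C@](C)(C#CC)C[C@H]2[C@]3(C)C=CC(=O)OC(C)(C)[C@H]3CC[C@]2(C)C1(C(=O)OC)C(=O)OC
F5 | step 18 | C12 ethyl ketone | C=C1[C@](C)(C(=O)CC)C[C@H]2[C@]3(C)C=CC(=O)OC(C)(C)[C@H]3CC[C@]2(C)C1(C(=O)OC)C(=O)OC
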